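The vessel was closed, stirred, isothermal and of constant volume; the loading of E stayed at 0.19 mol% while the charge of Z changed from flask to flask.

all flasks: E 0.19 mol%

|  | Z | remark | time |
|---|---|---|---|
| cedar | 0.13 M | run made earlier |  |
| maple | 1.9 M | run made earlier |  |
| blue | 0.15 M |  | 6.0 h |
| red | 0.30 M |  | 6.0 h |
| green | 0.60 M |  | 6.0 h |
| ochre | 1.2 M |  | 6.0 h |
| teal | 2.5 M |  | 6.0 h |

| run | time / h | J / % | G / % |
|---|---|---|---|
| cedar | 0.500 | 23 | 0 |
| cedar | 0.667 | 29 | 0 |
| cedar | 1.00 | 38 | 0 |
| cedar | 1.50 | 50 | 0 |
| cedar | 2.50 | 62 | 2 |
| cedar | 4.00 | 63 | 6 |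
| cedar | 6.00 | 57 | 6 |
| maple | 0.333 | 15 | 0 |
| maple | 1.00 | 34 | 1 |
| maple | 1.50 | 44 | 4 |
| maple | 2.50 | 48 | 14 |
| maple | 4.00 | 35 | 35 |
| maple | 5.00 | 23 | 49 |
| maple | 6.00 | 15 | 59 |

(standard deviation of a reading: 1.5 percentage points)

- the numbers in the tables scatter by 1.5 percentage points (one standard deviation)
- reactions considered so far: Z -> J; D + J -> D + G; J -> L; E -> D; D -> X
- "hardly changes" means that all values lie within two and a half points (for a concentration: within two and a half percent of the largest)

1. [J] at the end for blue, red, green, ochre, teal, in this order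
2. how that number moves from the first to the last of them (falls, then rises / hardly changes / rises, then falls / falls all the way / rises all the way)

At 6.00 h, J read 57% of the charge in cedar (0.13 M) and 15% in maple (1.9 M). I took the loss of J to G as pseudo-first-order, with a rate constant proportional to c_D and so to the charge at this loading, and therefore took the J share at the end to fall exponentially with the charge. The charge difference of cedar and maple over the logarithm of their share ratio gave 1.33 M: this is the fall charge c*, the charge of Z over which the J share drops by the factor e. Then c_J at the end goes as the charge times exp(−charge/c*), which peaks at a charge equal to c*. That lies above ochre's charge and below teal's, so I expected a rise and then a fall, with c_J of 0.305 M in ochre and 0.239 M in teal.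

The forecast gave 0.087 M, 0.156 M, 0.25 M, 0.325 M and 0.29 M from blue to teal, rises, then falls, holding that “At fixed mol%, catalyst concentration scales with [Z]0”, and its teal value was higher than mine. The flasks gave 0.0803 M, 0.143 M, 0.230 M, 0.299 M and 0.265 M in the same order, rises, then falls, with the turn at 1.5 M.

    Z → J (k = 0.530 /h)
    D + J → D + G (k = 3400 /M/h)
    J → L (k = 0.110 /h)
    E → D (k = 0.00850 /h)
    D → X (k = 0.0340 /h)

In blue at 1.23 h, J passed into L 11 times faster than into G. Ochre held 24.9% J at 6.00 h, and teal was charged 1.30 M higher, so c* scaled that share by 0.375 to 9.34%; teal held 10.6%.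

The readings come from a simulation from invented constants.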